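**Strategy.** In prostanoid numbering (C1 = carboxyl carbon, ring = C8–C12), the cyclopentane is read as a dimer of succinaldehyde. C6–C7–C8–C12 is one four-carbon dialdehyde; C9–C10–C11 plus one formyl carbon that is excised later is the other. In one flask, an (S)-proline-mediated aldol reaction joins C8 to C9 and an amine-salt aldol condensation joins C11 to C12. The step exploits the 1,3-oxygenated ring (C9 hydroxyl, C11 ketone) with its two-carbon C7–C6 arm at C8. It gives a cis-fused lactol enal that already carries C8, C9, the C9 oxygen and C6 at the aldehyde level. Conjugate addition at C12, ozonolysis to the C11 ketone and a Wittig reaction at C6 complete the skeleton.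

Key step: step 2

Remark: lactols 3, 4 and 13 are anomeric mixtures and enol ether 10 is an E/Z mixture; these centres are left unspecified in the SMILES and do not affect the outcome.

**Step 1**
Reactants: 1 2,5-dimethoxytetrahydrofuran (cis/trans mixture)
Product: 2 succinaldehyde
Conditions: H2O, 90 °C, 2 h; distil off MeOH/H2O; CH2Cl2 extraction; distil under reduced pressure, use at once
Reagents that add atoms: water, O
Why: Neutral aqueous hydrolysis of the cyclic bis-acetal (acetal hydrolysis) should release the monomeric dialdehyde, which is used fresh because it oligomerises on storage.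

**Step 2**
Reactants: 2 succinaldehyde (two molecules)
Product: 4 cis-fused bicyclic lactol enal, (3aR,6aS)-2-hydroxy-3,3a,6,6a-tetrahydro-2H-cyclopenta[b]furan-5-carbaldehyde, via lactol dialdehyde 3 (not isolated)
Conditions: (S)-proline (2 mol%), THF, rt, 20 h; then [Bn2NH2][O2CCF3] (2 mol%), rt, 14 h
Reagents that add atoms: none
Why: (S)-Proline turns one molecule of 2 into an enamine whose α-carbon (C8) adds to an aldehyde carbon (C9) of a second molecule (direct aldehyde–aldehyde aldol reaction), which forms C8–C9; the carboxylic acid of the catalyst holds the acceptor on one enamine face in a hydrogen-bonded chair transition state, so C8 and C9 arise together as the anti aldol of the required absolute sense (catalyst control). The C9 hydroxyl then closes onto the C6 aldehyde of the donor unit (5-exo-trig hemiacetalisation) to give the 2,3-cis lactol 3. Dibenzylammonium trifluoroacetate forms an enamine at C11 that attacks the C12 aldehyde (5-exo-trig, enolexo aldol addition), and loss of water gives the conjugated enal, which forms C11–C12 and closes the cyclopentene; only a cis ring fusion is possible, so the still epimerisable C8 is locked relative to C9. The closest known reaction types are the proline-catalysed cross-aldol reaction of two aldehydes and the amine-salt-mediated intramolecular aldol condensation. The step needs dimerisation to win over oligomerisation and one closure among several: a low catalyst loading and a first stage stopped before full conversion favour the dimer, the lactol masks the fourth aldehyde, and of the reversible aldol closures only the one through the C11 enamine can dehydrate to a conjugated enal, which drains the equilibria towards 4.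

**Step 3**
Reactants: 4 cis-fused bicyclic lactol enal
Product: 5 lactone enal, (3aR,6aS)-2-oxo-3,3a,6,6a-tetrahydro-2H-cyclopenta[b]furan-5-carbaldehyde
Conditions: TEMPO (10 mol%), PhI(OAc)2 (1.2 equiv), CH2Cl2, rt
Reagents that add atoms: none
Why: Oxoammonium oxidation should convert the hemiacetal into the γ-lactone while the conjugated aldehyde, not hydrated under anhydrous conditions, stays untouched; the lactone allows C6 to be returned to the lactol later by hydride instead of acid.

**Step 4**
Reactants: 6 oct-1-en-3-one
Product: 8 2-(2-bromoethyl)-2-pentyl-1,3-dioxolane, via 1-bromooctan-3-one 7 (not isolated)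
Conditions: HBr (gas), ethylene glycol (1.5 equiv), CH2Cl2, 0 °C → rt
Reagents that add atoms: hydrogen bromide, Br; ethylene glycol, OCCO
Why: Conjugate hydrobromination of the enone gives the β-bromo ketone, which the same acid ketalises with ethylene glycol (acetalisation) to a bromide suited to Grignard formation.

**Step 5**
Reactants: 5 lactone enal; 8 2-(2-bromoethyl)-2-pentyl-1,3-dioxolane
Product: 10 silyl enol ether of the 1,4-adduct, via Grignard reagent 9 (not isolated)
Conditions: 8, Mg turnings, THF, 25 °C; then 5, CuBr·SMe2 (10 mol%), TMSCl (2 equiv), HMPA (2 equiv), THF, −78 °C; Et3N, then hexane/aq. NaHCO3 work-up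
Reagents that add atoms: chlorotrimethylsilane, C[Si](C)(C)Cl
Why: Chlorotrimethylsilane-accelerated, copper-catalysed conjugate addition of the Grignard reagent to the enal should deliver the alkyl group to C12 from the convex face of the cis-fused bicycle, anti to the C8–C7 bond, which sets C12 trans to C8; the enolate is trapped as the silyl enol ether.

**Step 6**
Reactants: 10 silyl enol ether
Product: 11 keto lactone, (3aR,4R,6aS)-4-[2-(2-pentyl-1,3-dioxolan-2-yl)ethyl]tetrahydro-2H-cyclopenta[b]furan-2,5(3H)-dione
Conditions: O3, CH2Cl2, −78 °C; then Me2S, −78 °C → rt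
Reagents that add atoms: ozone, O=[O+][O-]
Why: Ozonolysis of the electron-rich enol ether double bond excises the former formyl carbon and leaves the C11 ketone; C12 is now α to the ketone and its trans relation to C8 is also the thermodynamic one.

**Step 7**
Reactants: 11 keto lactone
Product: 12 bis-ketal lactone (C11 ketone as 1,3-dioxolane)
Conditions: TMSOCH2CH2OTMS (1.5 equiv), TMSOTf (5 mol%), CH2Cl2, −78 → −20 °C; pyridine quench
Reagents that add atoms: 1,2-bis(trimethylsilyloxy)ethane, C[Si](C)(C)OCCO[Si](C)(C)C
Why: Aprotic ketalisation with the bis-silyl glycol under silyl triflate catalysis at low temperature should protect the C11 ketone without giving the β-acyloxy ketone a chance to eliminate the C9 oxygen.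

**Step 8**
Reactants: 12 bis-ketal lactone
Product: 13 bis-ketal lactol
Conditions: i-Bu2AlH (1.1 equiv), toluene, −78 °C; aq. potassium sodium tartrate
Reagents that add atoms: none
Why: The hydride adds once to the γ-lactone at −78 °C and the tetrahedral aluminate collapses only on work-up (partial lactone reduction), so the lactol should form without over-reduction; both ketals are inert.

**Step 9**
Reactants: 13 bis-ketal lactol; 14 (4-carboxybutyl)triphenylphosphonium bromide
Product: 16 bis-ketal hydroxy acid, the 11,15-bis(ethylene ketal) of the target, via ylide 15 (not isolated)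
Conditions: 14 (3 equiv), KOtBu (6 equiv), THF, 0 °C; then 13, 0 °C → rt; aq. NaH2PO4 work-up (pH 5)
Reagents that add atoms: none
Why: Wittig reaction of the non-stabilised ylide with the hydroxy aldehyde in equilibrium with the lactol should give the (5Z)-alkene through kinetic cis-oxaphosphetane formation, release the C9 hydroxyl, and leave the base-stable ketals untouched.

**Step 10**
Reactants: 16 bis-ketal hydroxy acid
Product: 17 13,14-dihydro-15-keto-PGD2
Conditions: AcOH/H2O/THF (6:3:1), 40 °C, stopped at full conversion
Reagents that add atoms: water, O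
Why: Mild aqueous acid should hydrolyse both dioxolanes (ketal hydrolysis) under conditions that β-hydroxy cyclopentanones of this family tolerate; C12, the only epimerisable centre, already has the favoured trans configuration.

**Compound list**

1 | 2,5-dimethoxytetrahydrofuran (cis/trans mixture) | COC1CCC(OC)O1 | starting material
2 | succinaldehyde (butanedial) | O=CCCC=O | intermediate
3 | (2S,3S)-5-hydroxy-2-(3-oxopropyl)oxolane-3-carbaldehyde (2,3-cis lactol form of the anti aldol dimer) | O=C[C@H]1CC(O)O[C@H]1CCC=O | intermediate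
4 | (3aR,6aS)-2-hydroxy-3,3a,6,6a-tetrahydro-2H-cyclopenta[b]furan-5-carbaldehyde | O=CC1=C[C@H]2CC(O)O[C@H]2C1 | intermediate
5 | (3aR,6aS)-2-oxo-3,3a,6,6a-tetrahydro-2H-cyclopenta[b]furan-5-carbaldehyde | O=CC1=C[C@H]2CC(=O)O[C@H]2C1 | intermediate
6 | oct-1-en-3-one | C=CC(=O)CCCCC | starting material
7 | 1-bromooctan-3-one | BrCCC(=O)CCCCC | intermediate
8 | 2-(2-bromoethyl)-2-pentyl-1,3-dioxolane | BrCCC1(CCCCC)OCCO1 | intermediate
9 | [2-(2-pentyl-1,3-dioxolan-2-yl)ethyl]magnesium bromide | Br[Mg]CCC1(CCCCC)OCCO1 | intermediate
10 | (3aR,4R,6aS)-4-[2-(2-pentyl-1,3-dioxolan-2-yl)ethyl]-5-[(trimethylsilyloxy)methylidene]hexahydro-2H-cyclopenta[b]furan-2-one | C[Si](C)(C)OC=C1C[C@@H]2OC(=O)C[C@@H]2[C@H]1CCC1(CCCCC)OCCO1 | intermediate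
11 | (3aR,4R,6aS)-4-[2-(2-pentyl-1,3-dioxolan-2-yl)ethyl]tetrahydro-2H-cyclopenta[b]furan-2,5(3H)-dione | CCCCCC1(CC[C@H]2C(=O)C[C@@H]3OC(=O)C[C@@H]32)OCCO1 | intermediate
12 | (3'aR,4'R,6'aS)-4'-[2-(2-pentyl-1,3-dioxolan-2-yl)ethyl]tetrahydro-2'H-spiro[1,3-dioxolane-2,5'-cyclopenta[b]furan]-2'-one | CCCCCC1(CC[C@H]2C3(OCCO3)C[C@@H]3OC(=O)C[C@@H]32)OCCO1 | intermediate
13 | (3'aR,4'R,6'aS)-4'-[2-(2-pentyl-1,3-dioxolan-2-yl)ethyl]hexahydro-2'H-spiro[1,3-dioxolane-2,5'-cyclopenta[b]furan]-2'-ol | CCCCCC1(CC[C@H]2C3(OCCO3)C[C@@H]3OC(O)C[C@@H]32)OCCO1 | intermediate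
14 | (4-carboxybutyl)triphenylphosphonium bromide | OC(=O)CCCC[P+](c1ccccc1)(c1ccccc1)c1ccccc1.[Br-] | starting material
15 | potassium 5-(triphenyl-λ5-phosphanylidene)pentanoate | [K+].[O-]C(=O)CCCC=P(c1ccccc1)(c1ccccc1)c1ccccc1 | intermediate
16 | (5Z)-11,11:15,15-bis(ethylenedioxy)-9α-hydroxyprost-5-en-1-oic acid | CCCCCC1(CC[C@H]2C3(OCCO3)C[C@H](O)[C@@H]2C/C=C\CCCC(=O)O)OCCO1 | intermediate
17 | 13,14-dihydro-15-keto-PGD2, (Z)-7-[(1R,2R,5S)-5-hydroxy-3-oxo-2-(3-oxooctyl)cyclopentyl]hept-5-enoic acid | CCCCCC(=O)CC[C@H]1C(=O)C[C@H](O)[C@@H]1C/C=C\CCCC(=O)O | target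

**Step count.** Total: 10 steps. Longest linear sequence: 9 steps (1, 2, 3, 5, 6, 7, 8, 9, 10); step 4 is the side branch.

**Steps most likely to fail**

Step 2. The symmetrical dialdehyde can oligomerise or condense at the wrong aldehyde, and the second aldol closure may stall, so that little material is funnelled to 4. The fallback sets out from 1 and comes back at 4; it differentiates the two four-carbon units by masking one aldehyde of each. Acid-catalysed methanolysis of 1 (MeOH, HC(OMe)3, cat. H2SO4) should give 1,1,4,4-tetramethoxybutane F1. Half-hydrolysis (Amberlyst 15, wet acetone, stopped at partial conversion, unreacted F1 recycled) should give 4,4-dimethoxybutanal F2, a mono-aldehyde that can undergo only one aldol event. Its (S)-proline-catalysed self-aldol reaction (DMF, 4 °C) should give the anti aldol (2S,3S)-2-(2,2-dimethoxyethyl)-3-hydroxy-6,6-dimethoxyhexanal F3, with the same C8–C9 bond and configurations as in 3. Aqueous CF3CO2H in THF with dibenzylammonium trifluoroacetate, added to the same flask, then unmasks both acetals, closes the lactol and effects the same C11–C12 aldol condensation, which returns 4.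

Step 5. The organomagnesium reagent may add to the lactone carbonyl, or act as a base at the γ-position of the enal and so trigger β-elimination of the C9 carboxylate, before conjugate transfer occurs. The fallback sets out from 4 and comes back at 12; it carries C6 at the acetal level through the organometallic step. MeOH/Amberlyst 15/MgSO4 should convert 4 into the methyl acetal enal F4. The same copper-catalysed addition of 9 with TMSCl should give the silyl enol ether F5, and ozonolysis (O3, then Me2S) the keto acetal F6. Jones oxidation (CrO3, aq. H2SO4, acetone, 0 °C) should oxidise the methyl acetal to the γ-lactone and at the same time hydrolyse the dioxolane, to give the diketo lactone F7. Double ketalisation with TMSOCH2CH2OTMS/TMSOTf returns 12.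

Step 10. Acid-promoted loss of water from the β-ketol (C9 hydroxyl, C11 ketone) to the conjugated cyclopentenone may compete with hydrolysis of the two cyclic ketals, and the acyclic C15 ketal may be unmasked only slowly; step 7 carries a related risk of β-elimination. The fallback sets out from 11 and comes back at 17; both ketones are carried as silyl-protected alcohols and restored by oxidation, so the β-ketol never meets the acid needed for ketal hydrolysis. Hydrolysis of the dioxolane of 11 (1 M HCl, THF, before any C9 hydroxyl is free) gives the diketo lactone F7 already described. NaBH4 (MeOH, −20 °C) should give the diol lactone F8 (epimers at C11 and C15, which converge later), and Et3SiCl/imidazole the bis(triethylsilyl) ether F9. i-Bu2AlH should give the lactol F10, and the Wittig reaction with 15 the 9-hydroxy acid F11. t-BuMe2SiCl/imidazole, with aqueous cleavage of the silyl ester on work-up, should give the 9-silyl ether F12. PPTS in MeOH should remove only the triethylsilyl groups to give the diol F13. Dess–Martin periodinane should oxidise C11 and C15 to the diketone F14. Aqueous HF in MeCN at 0 °C removes the remaining silyl group and returns 17.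

**Further compounds**

F1 | step 2 | 1,1,4,4-tetramethoxybutane | COC(OC)CCC(OC)OC
F2 | step 2 | 4,4-dimethoxybutanal | COC(OC)CCC=O
F3 | step 2 | (2S,3S)-2-(2,2-dimethoxyethyl)-3-hydroxy-6,6-dimethoxyhexanal | O=C[C@@H](CC(OC)OC)[C@@H](O)CCC(OC)OC
F4 | step 5 | (3aR,6aS)-2-methoxy-3,3a,6,6a-tetrahydro-2H-cyclopenta[b]furan-5-carbaldehyde | O=CC1=C[C@H]2CC(OC)O[C@H]2C1
F5 | step 5 | (3aR,4R,6aS)-2-methoxy-4-[2-(2-pentyl-1,3-dioxolan-2-yl)ethyl]-5-[(trimethylsilyloxy)methylidene]hexahydro-2H-cyclopenta[b]furan | C[Si](C)(C)OC=C1C[C@@H]2OC(OC)C[C@@H]2[C@H]1CCC1(CCCCC)OCCO1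
F6 | step 5 | (3aR,4R,6aS)-2-methoxy-4-[2-(2-pentyl-1,3-dioxolan-2-yl)ethyl]hexahydro-5H-cyclopenta[b]furan-5-one | CCCCCC1(CC[C@H]2C(=O)C[C@@H]3OC(OC)C[C@@H]32)OCCO1
F7 | step 5 | (3aR,4R,6aS)-4-(3-oxooctyl)tetrahydro-2H-cyclopenta[b]furan-2,5(3H)-dione | CCCCCC(=O)CC[C@H]1C(=O)C[C@@H]2OC(=O)C[C@@H]21
F8 | step 10 | (3aR,4R,6aS)-5-hydroxy-4-(3-hydroxyoctyl)hexahydro-2H-cyclopenta[b]furan-2-one (epimers at the two carbinol carbons) | CCCCCC(O)CC[C@H]1C(O)C[C@@H]2OC(=O)C[C@@H]21
F9 | step 10 | bis(triethylsilyl) ether of F8 | CCCCCC(O[Si](CC)(CC)CC)CC[C@H]1C(O[Si](CC)(CC)CC)C[C@@H]2OC(=O)C[C@@H]21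
F10 | step 10 | lactol from F9 | CCCCCC(O[Si](CC)(CC)CC)CC[C@H]1C(O[Si](CC)(CC)CC)C[C@@H]2OC(O)C[C@@H]21
F11 | step 10 | (5Z)-9α-hydroxy-11,15-bis(triethylsilyloxy)prost-5-en-1-oic acid | CCCCCC(O[Si](CC)(CC)CC)CC[C@H]1C(O[Si](CC)(CC)CC)C[C@H](O)[C@@H]1C/C=C\CCCC(=O)O
F12 | step 10 | (5Z)-9α-(tert-butyldimethylsilyloxy)-11,15-bis(triethylsilyloxy)prost-5-en-1-oic acid | CCCCCC(O[Si](CC)(CC)CC)CC[C@H]1C(O[Si](CC)(CC)CC)C[C@H](O[Si](C)(C)C(C)(C)C)[C@@H]1C/C=C\CCCC(=O)O
F13 | step 10 | (5Z)-9α-(tert-butyldimethylsilyloxy)-11,15-dihydroxyprost-5-en-1-oic acid | CCCCCC(O)CC[C@H]1C(O)C[C@H](O[Si](C)(C)C(C)(C)C)[C@@H]1C/C=C\CCCC(=O)O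
F14 | step 10 | (5Z)-9α-(tert-butyldimethylsilyloxy)-11,15-dioxoprost-5-en-1-oic acid | CCCCCC(=O)CC[C@H]1C(=O)C[C@H](O[Si](C)(C)C(C)(C)C)[C@@H]1C/C=C\CCCC(=O)O
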